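## Structural features

The target is a 2,3-dihydro-1,4-benzodioxine in which a benzene ring (ring A) is fused through C4a and C8a to a six-membered dioxane ring (ring B) made up of O1, C2, C3 and O4. C2 carries a 3,4,5-trimethoxyphenyl group and C3 a methyl group; these two stereocentres are neighbours, configured (2R,3S), which places aryl and methyl cis on ring B. Ring A carries an allyl group at C7, para to O4 and meta to O1, so the two ring oxygens are not interchangeable and each has to be bonded to the right carbon of ring B. Fragile points are the allyl group, whose double bond can move into conjugation under base, metal hydrides or palladium hydride, and the C2–O1 bond, a benzylic ether of an electron-rich arene that acid can ionise. The cis isomer is the less stable one, so it cannot be reached by equilibration and must be made under kinetic control. The real difficulty is thus the combination of absolute and relative control at two adjacent C–O carbons with an unambiguous O1/O4 regiochemistry relative to C7. The key step exploits that C2 is a benzylic carbinol carbon bonded to O1, hence the reduction product of an aryl ketone, and that the C3 methyl can be stored as an ester, which together with the ketone makes the C3–H (on the carbon already bonded to O4) acidic enough to racemise while the ketone is reduced.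

## Logic of the disconnections

The C7–CH2 bond of the allyl group is cut first, which leads from 11 back to 9 and 10. The allyl group is the one part of 11 that would be at risk under the hydride, base and hot copper conditions used earlier, so it is attached last and a chlorine atom holds its place. The gain is that every earlier compound carries only inert aryl halides. The demand is a palladium catalyst that inserts into an electron-rich aryl chloride and transfers allyl without moving the double bond.

Next the O1–C8a bond of 9 is cut, giving 8. This is an aryl–oxygen bond, so neither stereocentre takes part in its formation, and the cis relation in 9 follows directly from the anti relation in 8. The gain is an open chain in which both oxygens already sit on the correct carbons. The demand is that copper selects the C–Br bond over the C–Cl bond, and that the substrate has no acidic C–H and no second hydroxyl.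

The C3 methyl group of 8 is then traced back through the C–O bond of the sulfonate in 7 and the primary hydroxyl in 6 to the ester of 5. No skeletal bond is cut. The purpose is to recover the ester that made the neighbouring carbon acidic. Doing this before ring closure removes the base-sensitive centre and also the primary hydroxyl, which would otherwise close a six-membered ring of its own on the same bromide. The demand is a sulfonylation selective for the primary hydroxyl and a hydride displacement that spares the aryl bromide.

The C–H bond at the carbinol carbon of 5 is cut, giving 4. Both stereocentres disappear in this step backwards, since 4 is racemic and needs no chiral input. The demand is an enzyme that reduces only the ketone, accepts only one enantiomer of the rapidly racemising substrate and delivers hydride to the face that gives the anti product.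

The bond between the α-carbon and the aryloxy oxygen of 4 is cut, giving 2 and 3. The oxygen of 3 thereby becomes O4, which fixes the chlorine para to O4 (future C7) and the bromine on the future C8a without any regiochemical choice. The gain is two simple pieces. The demand is an SN2 reaction of a phenoxide at a secondary, doubly activated carbon.

Finally the C–Cl bond of 2 is cut, giving 1. The gain is a commercial β-keto ester. The demand is monochlorination at the methylene without attack on the trimethoxyphenyl ring.

## Other disconnections considered

Alternative 1: The cut runs through ring A itself: C4a–C8a, C5–C6 and C7–C8 are broken, so rings A and B both arise in one cyclotrimerisation.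
- Forward step: the bis(alkynyl ether) A1 (ethynyl on the benzylic oxygen, silylethynyl on the other) would be combined with pent-1-en-4-yne A2 under Cp*RuCl(cod) or RhCl(PPh3)3 to give the silylated benzodioxane A3. Protodesilylation would then lead to 11.
- In favour: the allyl group arrives inside A2, so no cross-coupling on an electron-rich aryl chloride and no tin reagent is needed. Both stereocentres are in place in A1 and are not touched by the metallacycle chemistry. Three C–C bonds and two rings form at once. The usual preference of such ruthenium catalysts for a meta relation between the alkyne substituent and a substituent on the diyne terminus points to the required C5/C7 pattern. On convergence, skeletal bonds formed per step and a tin-free end game, this alternative is the better plan.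
- Against: the stereochemical problem is only moved, because A1 needs the same anti 1-aryl-1,2-dioxygenated propane in enantiopure form, and asymmetric dihydroxylation of the (E)-alkene gives the syn series. The two oxygens must receive two different alkynyl groups in turn, each by a dichlorovinyl ether and elimination sequence. Benzylic alkynyl ethers are prone to sigmatropic rearrangement on mild warming, and alkynyl ethers hydrate easily. Regiocontrol rests on a silyl directing group, and a C6-allyl isomer would be a constitutional isomer of A3 that is hard to remove. The alkene of A2 may enter the metallacycle in place of the alkyne. The final desilylation by acid endangers the benzylic C2–O1 bond.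
- Comparison: in the chosen plan an SN2 reaction and an aryl etherification assign O4 and O1 with no regiochemical question left open, whereas the cyclotrimerisation leaves one. In step count the alternative should be longer (chiral diol, two ynol ether installations, cyclotrimerisation, desilylation) than the eight steps chosen.

Alternative 2: The cut is made at the two ring C–O bonds O1–C2 and O4–C4a.
- Forward step: the phenoxide of 4-fluoro-3-hydroxybenzaldehyde A5 (Cs2CO3, DMF) would open the trans epoxide A4 at its benzylic carbon with inversion. The alkoxide released on the neighbouring carbon would then displace the fluoride para to the formyl group and close ring B to the aldehyde A6.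
- In favour: the stereochemistry comes from one well-established asymmetric epoxidation of an (E)-propenylarene. Inversion at C2 and retention at C3 turn the trans epoxide into the cis ring by design. Two C–O bonds and the ring form in one operation without a transition metal. The substitution pattern of A5 (hydroxyl meta, fluorine para to formyl) encodes the O1/O4 regiochemistry. In step economy this is the better plan: A6 could be reached in about two steps, and even with about three more to turn formyl into allyl (reduction, bromination, copper-mediated vinyl coupling) the total stays below eight.
- Against: both epoxide carbons are secondary, and under basic conditions the phenoxide is not expected to discriminate cleanly. Attack at the methyl-bearing carbon followed by the same fluoride displacement would give the transposed 2-methyl-3-aryl ring system, a constitutional isomer of A6. The benzylic carbon bears a donor-substituted aryl group, so partial ionisation could leak material into the trans series. The phenoxide of A5 is a weak nucleophile and can attack the activated fluoride of a second molecule of A5. The formyl-to-allyl conversion passes through a reactive benzylic halide.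
- Comparison: the chosen plan settles each question in a separate event (SN2 at the α-carbon for O4, enzymatic hydride delivery for configuration, retentive arylation for O1), while the domino step asks one reagent to solve regio- and stereochemistry together. The two plans are equal in that both finish with an operation at C7.

Alternative 3: The cut is the C2–aryl bond.
- Forward step: 3,4,5-trimethoxyphenyl triflate A7 and 7-chloro-3-methyl-1,4-benzodioxine A8 would be joined under Pd(OAc)2 and one enantiomer of BINAP. The arylpalladium cation adds across C2=C3 with aryl to C2 and palladium to C3. β-Hydride elimination can then only take a methyl hydrogen, because the C2–H is anti to palladium, giving the exocyclic enol ether A9. Hydrogenation from the face opposite the aryl group would give 9, where this plan joins the chosen route.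
- In favour: it is a catalytic asymmetric C–C bond formation. The aryl group enters late, which is the better arrangement if analogues with other aryl groups are wanted. C3 is then set by substrate control in the cis sense required. The mechanism itself protects the new stereocentre in the first elimination. The step count is about equal (roughly three steps to A8, then arylation, hydrogenation and allylation), so on step economy the two plans are level.
- Against: intermolecular asymmetric Heck reactions are dependable for a small group of unhindered cyclic alkenes. A8 is a trisubstituted, doubly oxygenated alkene whose insertion must create a fully substituted carbon–palladium centre, and the regiochemistry of insertion is not secured. Re-addition of the palladium hydride can move the double bond back into ring B, and that endocyclic isomer has no stereocentre. A9 is an acid-labile enol ether. A8 is not commercial, and its synthesis meets the same O1/O4-versus-chlorine regiochemistry problem. The hydrogenation must spare the C–Cl bond and the benzylic C2–O1 bond.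
- Comparison: the chosen plan takes its selectivity from an enzyme class established for racemising β-keto esters, the alternative from a ligand in a reaction class not developed for this alkene type. Both need the same final allylation of 9.

Key step: step 3

Assumption: "anti" means that hydroxyl and aryloxy lie on opposite sides when the chain aryl–C–C–ester is drawn zigzag (the erythro series), and a ketoreductase with this selectivity is taken to be identifiable in a commercial enzyme panel.

## Route

Step 1
Reactants: 1 ethyl 3-oxo-3-(3,4,5-trimethoxyphenyl)propanoate
Product: 2 ethyl 2-chloro-3-oxo-3-(3,4,5-trimethoxyphenyl)propanoate (racemic)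
Conditions: SO2Cl2 (1.0 equiv), CH2Cl2, 0 °C to rt
Reagents that add atoms: sulfuryl chloride, O=S(=O)(Cl)Cl
Why: Electrophilic α-chlorination of the enol of a β-keto ester; the doubly activated methylene reacts far faster than the aroyl-deactivated trimethoxyphenyl ring, and one equivalent at low temperature limits dichlorination.

Step 2
Reactants: 2 ethyl 2-chloro-3-oxo-3-(3,4,5-trimethoxyphenyl)propanoate; 3 2-bromo-4-chlorophenol
Product: 4 ethyl 2-(2-bromo-4-chlorophenoxy)-3-oxo-3-(3,4,5-trimethoxyphenyl)propanoate (racemic)
Conditions: K2CO3 (1.2 equiv), acetone, rt to 50 °C
Reagents that add atoms: none
Why: Williamson-type SN2 displacement of the activated α-chloride by the phenoxide; the phenol oxygen becomes O4, so chlorine ends para to O4 (future C7) and bromine on the future C8a.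

Step 3
Reactants: 4 ethyl 2-(2-bromo-4-chlorophenoxy)-3-oxo-3-(3,4,5-trimethoxyphenyl)propanoate (racemic)
Product: 5 ethyl (2R,3R)-2-(2-bromo-4-chlorophenoxy)-3-hydroxy-3-(3,4,5-trimethoxyphenyl)propanoate
Conditions: ketoreductase (anti-selective, chosen by panel screening), NADP+ (cat.), glucose dehydrogenase, D-glucose, KH2PO4/K2HPO4 buffer pH 7.0 (pH held with NaOH), DMSO (10% v/v), 30 °C
Reagents that add atoms: none
Why: The enzyme binds one enantiomer of 4 next to NADPH and transfers the C4 hydride of the dihydronicotinamide to one face of the aryl ketone while the catalytic tyrosine protonates the oxygen; glucose dehydrogenase returns NADP+ to NADPH at the expense of glucose. The closest known reaction type is the ketoreductase dynamic kinetic resolution of α-alkyl, α-halo and α-amido β-keto esters. No ring is closed. The carbinol centre (future C2, R) is set by the face of hydride delivery that the active site imposes, and the aryloxy-bearing centre (future C3, R at this stage) by the enzyme accepting only one enantiomer of the substrate. The unreacted enantiomer is fed back through the enol, because the C–H flanked by ketone, ester and aryloxy oxygen should exchange at pH 7 much faster than reduction occurs, whereas the product has lost the ketone and no longer epimerises. The step needs anti diastereoselectivity, high enantioselectivity and chemoselectivity for the ketone over the ester; these are properties of the enzyme, helped by the clear difference in shape between the flat trimethoxyphenyl group and the branched methine on either side of the carbonyl. Neutral pH and 30 °C keep ester hydrolysis and retro-aldol cleavage slow.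

Step 4
Reactants: 5 ethyl (2R,3R)-2-(2-bromo-4-chlorophenoxy)-3-hydroxy-3-(3,4,5-trimethoxyphenyl)propanoate
Product: 6 (1R,2S)-2-(2-bromo-4-chlorophenoxy)-1-(3,4,5-trimethoxyphenyl)propane-1,3-diol
Conditions: LiBH4 (2 equiv), THF, 0 °C to rt
Reagents that add atoms: none
Why: Lithium-assisted borohydride reduction of the ester, fast for a β-hydroxy ester and too weakly basic at this temperature for retro-aldol or epimerisation; both centres are retained, and the descriptor at the aryloxy carbon changes from R to S only because CH2OH ranks below the carbinol carbon.

Step 5
Reactants: 6 (1R,2S)-2-(2-bromo-4-chlorophenoxy)-1-(3,4,5-trimethoxyphenyl)propane-1,3-diol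
Product: 7 (2S,3R)-2-(2-bromo-4-chlorophenoxy)-3-hydroxy-3-(3,4,5-trimethoxyphenyl)propyl 4-methylbenzenesulfonate
Conditions: TsCl (1.05 equiv), Et3N, DMAP (cat.), CH2Cl2, −10 to 0 °C
Reagents that add atoms: 4-methylbenzenesulfonyl chloride, Cc1ccc(cc1)S(=O)(=O)Cl
Why: Kinetically controlled sulfonylation; the primary hydroxyl reacts much faster than the secondary benzylic one, which is flanked by the aryl ring and the aryloxy-bearing carbon.

Step 6
Reactants: 7 (2S,3R)-2-(2-bromo-4-chlorophenoxy)-3-hydroxy-3-(3,4,5-trimethoxyphenyl)propyl 4-methylbenzenesulfonate
Product: 8 (1R,2S)-2-(2-bromo-4-chlorophenoxy)-1-(3,4,5-trimethoxyphenyl)propan-1-ol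
Conditions: LiEt3BH (3 equiv), THF, 0 °C to rt; then aq. NH4Cl
Reagents that add atoms: none
Why: SN2 displacement of a primary sulfonate by the strongly nucleophilic triethylborohydride (one equivalent is consumed by the hydroxyl); the reaction occurs at the CH2 carbon, so neither stereocentre is touched, and aryl bromide and chloride are inert to this hydride at room temperature.

Step 7
Reactants: 8 (1R,2S)-2-(2-bromo-4-chlorophenoxy)-1-(3,4,5-trimethoxyphenyl)propan-1-ol
Product: 9 (2R,3S)-7-chloro-3-methyl-2-(3,4,5-trimethoxyphenyl)-2,3-dihydro-1,4-benzodioxine
Conditions: CuI (10 mol%), 3,4,7,8-tetramethyl-1,10-phenanthroline (20 mol%), Cs2CO3 (2 equiv), toluene, 110 °C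
Reagents that add atoms: none
Why: Intramolecular Ullmann-type C–O coupling: the caesium alkoxide binds monovalent copper, which inserts into the neighbouring C–Br bond (much faster than into C–Cl) and closes the six-membered ring B by forming O1–C8a; the C2–O1 bond is never broken and no acidic C–H remains, so both centres are retained and the anti chain becomes the cis ring.

Step 8
Reactants: 9 (2R,3S)-7-chloro-3-methyl-2-(3,4,5-trimethoxyphenyl)-2,3-dihydro-1,4-benzodioxine; 10 allyltributylstannane
Product: 11 (2R,3S)-7-allyl-3-methyl-2-(3,4,5-trimethoxyphenyl)-2,3-dihydro-1,4-benzodioxine
Conditions: Pd2(dba)3 (1.5 mol%), P(t-Bu)3 (6 mol%), CsF (2.2 equiv), 1,4-dioxane, 100 °C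
Reagents that add atoms: none
Why: Stille cross-coupling; the bulky, electron-rich phosphine lets zerovalent palladium insert into the deactivated C–Cl bond, fluoride activates the stannane for transmetalation of allyl in preference to butyl, and reductive elimination forms the C7–CH2 bond without involving a stereocentre; the reaction is stopped at full conversion to limit double-bond migration.

## Compound list

1 | ethyl 3-oxo-3-(3,4,5-trimethoxyphenyl)propanoate | CCOC(=O)CC(=O)c1cc(OC)c(OC)c(OC)c1 | starting material
2 | ethyl 2-chloro-3-oxo-3-(3,4,5-trimethoxyphenyl)propanoate (racemic) | CCOC(=O)C(Cl)C(=O)c1cc(OC)c(OC)c(OC)c1 | intermediate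
3 | 2-bromo-4-chlorophenol | Oc1ccc(Cl)cc1Br | starting material
4 | ethyl 2-(2-bromo-4-chlorophenoxy)-3-oxo-3-(3,4,5-trimethoxyphenyl)propanoate (racemic) | CCOC(=O)C(Oc1ccc(Cl)cc1Br)C(=O)c1cc(OC)c(OC)c(OC)c1 | intermediate
5 | ethyl (2R,3R)-2-(2-bromo-4-chlorophenoxy)-3-hydroxy-3-(3,4,5-trimethoxyphenyl)propanoate | O[C@H](c1cc(OC)c(OC)c(OC)c1)[C@H](C(=O)OCC)Oc1ccc(Cl)cc1Br | intermediate
6 | (1R,2S)-2-(2-bromo-4-chlorophenoxy)-1-(3,4,5-trimethoxyphenyl)propane-1,3-diol | O[C@H](c1cc(OC)c(OC)c(OC)c1)[C@H](CO)Oc1ccc(Cl)cc1Br | intermediate
7 | (2S,3R)-2-(2-bromo-4-chlorophenoxy)-3-hydroxy-3-(3,4,5-trimethoxyphenyl)propyl 4-methylbenzenesulfonate | O[C@H](c1cc(OC)c(OC)c(OC)c1)[C@H](COS(=O)(=O)c1ccc(C)cc1)Oc1ccc(Cl)cc1Br | intermediate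
8 | (1R,2S)-2-(2-bromo-4-chlorophenoxy)-1-(3,4,5-trimethoxyphenyl)propan-1-ol | O[C@H](c1cc(OC)c(OC)c(OC)c1)[C@H](C)Oc1ccc(Cl)cc1Br | intermediate
9 | (2R,3S)-7-chloro-3-methyl-2-(3,4,5-trimethoxyphenyl)-2,3-dihydro-1,4-benzodioxine | Clc1ccc2c(c1)O[C@H](c1cc(OC)c(OC)c(OC)c1)[C@H](C)O2 | intermediate
10 | allyltributylstannane | C=CC[Sn](CCCC)(CCCC)CCCC | starting material
11 | (2R,3S)-7-allyl-3-methyl-2-(3,4,5-trimethoxyphenyl)-2,3-dihydro-1,4-benzodioxine | C=CCc1ccc2c(c1)O[C@H](c1cc(OC)c(OC)c(OC)c1)[C@H](C)O2 | target

## Step count and least certain steps

Total step count: 8. Longest linear sequence: 8 steps (1 to 11); 3 and 10 are commercial and enter at steps 2 and 8.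

Step 3 (key step). The most likely failure is that no enzyme of the panel combines acceptance of a ketone flanked by two bulky groups with anti selectivity, so that conversion is poor or the syn diastereomer is formed. Ester hydrolysis by esterase impurities followed by decarboxylation may also drain the substrate. The fallback replaces catalyst control by the chiral pool and chelation control.
- It sets out from 3: a Mitsunobu reaction with ethyl (R)-lactate (PPh3, diisopropyl azodicarboxylate, THF, 0 °C to rt) should give, with inversion, ethyl (2S)-2-(2-bromo-4-chlorophenoxy)propanoate F1.
- MeNH(OMe)·HCl with i-PrMgCl (THF, −20 °C) should convert this into the Weinreb amide (2S)-2-(2-bromo-4-chlorophenoxy)-N-methoxy-N-methylpropanamide F2.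
- Commercial 3,4,5-trimethoxyphenylmagnesium bromide (THF, −20 to 0 °C) should give the ketone (2S)-2-(2-bromo-4-chlorophenoxy)-1-(3,4,5-trimethoxyphenyl)propan-1-one F3.
- Zn(BH4)2 in Et2O at −20 °C should deliver hydride to the zinc chelate of the carbonyl and aryloxy oxygens from the side of the small hydrogen (Cram chelate model), giving the anti alcohol. The fallback comes back to the route at 8.
- Compounds 4 to 7 are bypassed. The price is substrate control in place of enzyme control and a ketone whose α-centre can epimerise under base.

Step 8. Oxidative addition into the electron-rich C–Cl bond may be slow, and at 100 °C palladium hydride re-addition can move the allyl double bond into conjugation with ring A. The fallback reverses the polarity of the coupling and avoids tin.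
- It sets out from 9: a Miyaura borylation (Pd2(dba)3, XPhos, bis(pinacolato)diboron, KOAc, 1,4-dioxane, 100 °C) should give (2R,3S)-3-methyl-7-(4,4,5,5-tetramethyl-1,3,2-dioxaborolan-2-yl)-2-(3,4,5-trimethoxyphenyl)-2,3-dihydro-1,4-benzodioxine F4.
- A Suzuki-type coupling with allyl bromide (Pd(PPh3)4, K2CO3, THF/H2O, 60 °C) should then give the allyl compound at a temperature where migration is slower. The fallback comes back to the route at 11.

Step 7. C–O bond formation from a hindered secondary benzylic alkoxide may be sluggish at copper, which lets hydrodebromination compete. The fallback sets out from 8 and comes back at 9 without a new compound (F0). It forms the same bond in a different catalytic manifold, a palladium-catalysed etherification (Pd(OAc)2, a bulky di-tert-butyl biarylphosphine, Cs2CO3, toluene, 80 °C). Here oxidative addition of the C–Br bond to zerovalent palladium is followed by C–O reductive elimination from a divalent palladium alkoxide; the bulky ligand is needed to outrun β-hydride elimination of that alkoxide.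

Step 6. The benzylic alkoxide formed by the first equivalent of hydride may itself displace the sulfonate (four-membered ring formation), or hydride attack at the β-branched, β-oxygenated carbon may be slow. The fallback replaces ionic by radical reduction.
- It sets out from 7: NaI in acetone at reflux should give (1R,2R)-2-(2-bromo-4-chlorophenoxy)-3-iodo-1-(3,4,5-trimethoxyphenyl)propan-1-ol F5. The descriptor at C2 changes only because CH2I outranks the carbinol carbon.
- (Me3Si)3SiH with AIBN (cat.) in toluene at 80 °C should then abstract the alkyl iodine far faster than the aryl bromine and give the methyl compound. The fallback comes back to the route at 8.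

## Further compounds

F1 | step 3 | ethyl (2S)-2-(2-bromo-4-chlorophenoxy)propanoate | CCOC(=O)[C@H](C)Oc1ccc(Cl)cc1Br
F2 | step 3 | (2S)-2-(2-bromo-4-chlorophenoxy)-N-methoxy-N-methylpropanamide | CON(C)C(=O)[C@H](C)Oc1ccc(Cl)cc1Br
F3 | step 3 | (2S)-2-(2-bromo-4-chlorophenoxy)-1-(3,4,5-trimethoxyphenyl)propan-1-one | O=C(c1cc(OC)c(OC)c(OC)c1)[C@H](C)Oc1ccc(Cl)cc1Br
F4 | step 8 | (2R,3S)-3-methyl-7-(4,4,5,5-tetramethyl-1,3,2-dioxaborolan-2-yl)-2-(3,4,5-trimethoxyphenyl)-2,3-dihydro-1,4-benzodioxine | CC1(C)OB(OC1(C)C)c1ccc2c(c1)O[C@H](c1cc(OC)c(OC)c(OC)c1)[C@H](C)O2
F0 | step 7 | none | none
F5 | step 6 | (1R,2R)-2-(2-bromo-4-chlorophenoxy)-3-iodo-1-(3,4,5-trimethoxyphenyl)propan-1-ol | O[C@H](c1cc(OC)c(OC)c(OC)c1)[C@H](CI)Oc1ccc(Cl)cc1Br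
A1 | alternative 1 | 5-[(1R,2S)-1-(ethynyloxy)-2-{[(trimethylsilyl)ethynyl]oxy}propyl]-1,2,3-trimethoxybenzene | C#CO[C@H](c1cc(OC)c(OC)c(OC)c1)[C@H](C)OC#C[Si](C)(C)C
A2 | alternative 1 | pent-1-en-4-yne | C=CCC#C
A3 | alternative 1 | (2R,3S)-7-allyl-3-methyl-5-(trimethylsilyl)-2-(3,4,5-trimethoxyphenyl)-2,3-dihydro-1,4-benzodioxine | C=CCc1cc([Si](C)(C)C)c2c(c1)O[C@H](c1cc(OC)c(OC)c(OC)c1)[C@H](C)O2
A4 | alternative 2 | (2S,3S)-2-methyl-3-(3,4,5-trimethoxyphenyl)oxirane | C[C@@H]1O[C@H]1c1cc(OC)c(OC)c(OC)c1
A5 | alternative 2 | 4-fluoro-3-hydroxybenzaldehyde | O=Cc1ccc(F)c(O)c1
A6 | alternative 2 | (2R,3S)-7-formyl-3-methyl-2-(3,4,5-trimethoxyphenyl)-2,3-dihydro-1,4-benzodioxine | O=Cc1ccc2c(c1)O[C@H](c1cc(OC)c(OC)c(OC)c1)[C@H](C)O2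
A7 | alternative 3 | 3,4,5-trimethoxyphenyl trifluoromethanesulfonate | COc1cc(OS(=O)(=O)C(F)(F)F)cc(OC)c1OC
A8 | alternative 3 | 7-chloro-3-methyl-1,4-benzodioxine | CC1=COc2cc(Cl)ccc2O1
A9 | alternative 3 | (R)-7-chloro-3-methylidene-2-(3,4,5-trimethoxyphenyl)-2,3-dihydro-1,4-benzodioxine | Clc1ccc2c(c1)O[C@H](c1cc(OC)c(OC)c(OC)c1)C(=C)O2
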